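The route rests on disconnecting the bond between C3 of the 2-pyranone ring and the quaternary carbon of the 1,1-dimethylallyl group. C3 sits between the C2 lactone carbonyl and the oxygen-bearing C4, so it can be turned into a carbene centre. The precursor is therefore 3-diazo-6-phenylpyran-2,4-dione, partnered with prenyl phenyl sulfide. In one operation a rhodium carbenoid is trapped on sulfur and the resulting ylide delivers the prenyl unit to C3 with allyl inversion, giving the reverse-prenylated, sulfenylated dione. Thiolate removal of sulfur then re-aromatises the ring, and O4 is acylated with a silyl-protected 3-hydroxy-3-methylbutanoyl chloride before desilylation.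

Key step: step 5

Remark: the target has no stereocentre; the single stereocentre met on the way (C3 of the key-step product) is racemic and disappears in the following step.

Step 1
Reactants: 1 ethyl acetoacetate; 2 methyl benzoate
Product: 4 ethyl 3,5-dioxo-5-phenylpentanoate, via ethyl acetoacetate dianion 3 (not isolated)
Conditions: 1 (2.0 equiv), LiN(i-Pr)2 (4.1 equiv), THF, 0 °C; 2 (1.0 equiv), 0 °C → rt; aq. HCl
Reagents that add atoms: none
Why: Claisen-type acylation of a β-keto ester dianion (Huckin–Weiler conditions): the terminal carbanion of 3 is the most nucleophilic site and adds to the non-enolisable ester 2, and the second equivalent of 3 takes up the acidic proton of the product so that the acylation does not stall.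

Step 2
Reactants: 4 ethyl 3,5-dioxo-5-phenylpentanoate
Product: 5 4-hydroxy-6-phenyl-2H-pyran-2-one
Conditions: DBU (1.2 equiv), PhMe, reflux; aq. HCl
Reagents that add atoms: none
Why: Base-mediated lactonisation of a 3,5-dioxo ester: the C5 enolate oxygen attacks the ethyl ester (6-exo-trig), ethanol is lost and the ring is locked as the aromatic 4-hydroxy-2-pyranone.

Step 3
Reactants: 5 4-hydroxy-6-phenyl-2H-pyran-2-one
Product: 6 3-diazo-6-phenyl-2H-pyran-2,4(3H)-dione
Conditions: 4-AcNHC6H4SO2N3 (p-ABSA, 1.1 equiv), Et3N, MeCN, 0 °C → rt
Reagents that add atoms: 4-acetamidobenzenesulfonyl azide (p-ABSA), CC(=O)Nc1ccc(cc1)S(=O)(=O)N=[N+]=[N-]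
Why: Regitz diazo transfer: the C3 enolate of the cyclic β-keto lactone, the only doubly activated carbon, attacks the terminal nitrogen of the sulfonyl azide and the adduct fragments to the 2-diazo-1,3-dicarbonyl compound and the sulfonamide.

Step 4
Reactants: 7 1-bromo-3-methylbut-2-ene; 8 sodium benzenethiolate
Product: 9 (3-methylbut-2-en-1-yl)(phenyl)sulfane
Conditions: EtOH, 0 °C → rt
Reagents that add atoms: none
Why: SN2 thioetherification: the soft thiolate displaces bromide at the unhindered primary allylic carbon, so the linear prenyl sulfide should form without allylic transposition.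

Step 5
Reactants: 6 3-diazo-6-phenyl-2H-pyran-2,4(3H)-dione; 9 (3-methylbut-2-en-1-yl)(phenyl)sulfane
Product: 11 racemic 3-(2-methylbut-3-en-2-yl)-6-phenyl-3-(phenylsulfanyl)-2H-pyran-2,4(3H)-dione, via sulfonium ylide 10 (not isolated)
Conditions: Rh2(OAc)4 (2 mol %), 9 (2 equiv), PhMe, 80 °C, slow addition of 6
Reagents that add atoms: none
Why: The divalent rhodium dimer Rh2(OAc)4 extrudes N2 from 6 to give an electrophilic carbenoid at C3, the sulfur lone pair of 9 intercepts it to form the doubly acyl-stabilised ylide 10, and 10 undergoes a concerted suprafacial [2,3]-sigmatropic shift through a five-membered envelope transition state in which C3 bonds to the dimethyl-substituted allyl terminus while the S–CH2 bond breaks and the vinyl group is released. The closest known reaction type is the Doyle–Kirmse reaction of 2-diazo-1,3-dicarbonyl compounds with allyl and prenyl aryl sulfides under rhodium or copper catalysis. No ring is closed. The new C3 stereocentre should form as a racemate because neither substrate nor catalyst is chiral, which is immaterial since step 6 removes it. The step needs capture at sulfur to outrun attack of the carbenoid on the trisubstituted alkene of 9, and needs the [2,3] shift to outrun a [1,2] (Stevens) migration or transfer of the allyl group to the enolate oxygen; the higher nucleophilicity of sulfur, the excess of 9 with slow addition of 6, and the allyl terminus held in reach of the ylide carbon should secure this, and with C4 present as a ketone no hydroxyl can add to the new vinyl group. Heating to 80 °C is chosen because bis-acyl sulfonium ylides rearrange sluggishly at room temperature, while higher temperatures are avoided to keep the congested dione from drifting by a [3,3] shift.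

Step 6
Reactants: 11 racemic 3-(2-methylbut-3-en-2-yl)-6-phenyl-3-(phenylsulfanyl)-2H-pyran-2,4(3H)-dione
Product: 13 4-hydroxy-3-(2-methylbut-3-en-2-yl)-6-phenyl-2H-pyran-2-one, via sodium pyranolate 12 (not isolated)
Conditions: PhSNa (8, 1.5 equiv), DMF, 0 °C; cold aq. HCl to pH 3
Reagents that add atoms: none
Why: Thiophilic desulfenylation of an α-sulfenyl β-dicarbonyl compound: the thiolate attacks sulfur, PhSSPh departs and C3 leaves as the aromatic 4-oxidopyranone 12, which erases the C3 stereocentre, and brief cold acidification keeps the free 4-hydroxyl from adding to the vinyl group.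

Step 7
Reactants: 14 3-hydroxy-3-methylbutanoic acid
Product: 16 3-methyl-3-[(triethylsilyl)oxy]butanoic acid, via bis-silyl derivative 15 (not isolated)
Conditions: TESOTf (2.3 equiv), 2,6-lutidine, CH2Cl2, −78 → 0 °C; then K2CO3, MeOH/H2O, 0 °C; aq. HCl to pH 4
Reagents that add atoms: triethylsilyl trifluoromethanesulfonate (TESOTf), CC[Si](CC)(CC)OS(=O)(=O)C(F)(F)F
Why: Exhaustive silylation followed by selective silyl ester cleavage: the silyl triflate covers both the carboxyl and the hindered tertiary hydroxyl, and carbonate in aqueous methanol removes only the far more labile silyl ester.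

Step 8
Reactants: 16 3-methyl-3-[(triethylsilyl)oxy]butanoic acid; 13 4-hydroxy-3-(2-methylbut-3-en-2-yl)-6-phenyl-2H-pyran-2-one
Product: 18 3-(2-methylbut-3-en-2-yl)-2-oxo-6-phenyl-2H-pyran-4-yl 3-methyl-3-[(triethylsilyl)oxy]butanoate, via acid chloride 17 (not isolated)
Conditions: 16, Me2C=C(Cl)NMe2 (Ghosez reagent, 1.1 equiv), CH2Cl2, 0 °C → rt; then 13, pyridine, DMAP (cat.), CH2Cl2, 0 °C → rt
Reagents that add atoms: none
Why: Acid chloride formation under neutral conditions with the α-chloroenamine, then pyridine/DMAP O-acylation (Einhorn conditions): the silyl ether is spared, and the acidic 4-hydroxyl is the only acceptor because C3 already carries the tertiary alkyl group and cannot be C-acylated.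

Step 9
Reactants: 18 3-(2-methylbut-3-en-2-yl)-2-oxo-6-phenyl-2H-pyran-4-yl 3-methyl-3-[(triethylsilyl)oxy]butanoate
Product: 19 3-(2-methylbut-3-en-2-yl)-2-oxo-6-phenyl-2H-pyran-4-yl 3-hydroxy-3-methylbutanoate (target)
Conditions: HF·pyridine, pyridine, THF, 0 °C → rt; cold pH 7 phosphate buffer
Reagents that add atoms: none
Why: Fluoride-mediated desilylation with buffered HF·pyridine: the Si–O bond is cleaved under weakly acidic conditions that should leave the activated enol ester and the vinyl group alone, whereas basic fluoride would risk loss of the acyl group.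

Compound list
1 | ethyl acetoacetate | CCOC(=O)CC(C)=O | starting material
2 | methyl benzoate | COC(=O)c1ccccc1 | starting material
3 | ethyl acetoacetate dianion (dilithium dienolate) | [Li+].[Li+].C=C([O-])C=C([O-])OCC | intermediate
4 | ethyl 3,5-dioxo-5-phenylpentanoate | CCOC(=O)CC(=O)CC(=O)c1ccccc1 | intermediate
5 | 4-hydroxy-6-phenyl-2H-pyran-2-one | O=c1cc(O)cc(-c2ccccc2)o1 | intermediate
6 | 3-diazo-6-phenyl-2H-pyran-2,4(3H)-dione | [N-]=[N+]=C1C(=O)C=C(c2ccccc2)OC1=O | intermediate
7 | 1-bromo-3-methylbut-2-ene | CC(C)=CCBr | starting material
8 | sodium benzenethiolate | [Na+].[S-]c1ccccc1 | starting material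
9 | (3-methylbut-2-en-1-yl)(phenyl)sulfane | CC(C)=CCSc1ccccc1 | intermediate
10 | (3-methylbut-2-en-1-yl)(phenyl)sulfonium 2,4-dioxo-6-phenyl-2H-pyran-3-ylide | CC(C)=CC[S+](c1ccccc1)[C-]1C(=O)C=C(c2ccccc2)OC1=O | intermediate
11 | 3-(2-methylbut-3-en-2-yl)-6-phenyl-3-(phenylsulfanyl)-2H-pyran-2,4(3H)-dione (racemic at C3) | C=CC(C)(C)C1(Sc2ccccc2)C(=O)C=C(c2ccccc2)OC1=O | intermediate
12 | sodium 3-(2-methylbut-3-en-2-yl)-2-oxo-6-phenyl-2H-pyran-4-olate | [Na+].C=CC(C)(C)c1c([O-])cc(-c2ccccc2)oc1=O | intermediate
13 | 4-hydroxy-3-(2-methylbut-3-en-2-yl)-6-phenyl-2H-pyran-2-one | C=CC(C)(C)c1c(O)cc(-c2ccccc2)oc1=O | intermediate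
14 | 3-hydroxy-3-methylbutanoic acid | CC(C)(O)CC(=O)O | starting material
15 | triethylsilyl 3-methyl-3-[(triethylsilyl)oxy]butanoate | CC[Si](CC)(CC)OC(C)(C)CC(=O)O[Si](CC)(CC)CC | intermediate
16 | 3-methyl-3-[(triethylsilyl)oxy]butanoic acid | CC[Si](CC)(CC)OC(C)(C)CC(=O)O | intermediate
17 | 3-methyl-3-[(triethylsilyl)oxy]butanoyl chloride | CC[Si](CC)(CC)OC(C)(C)CC(=O)Cl | intermediate
18 | 3-(2-methylbut-3-en-2-yl)-2-oxo-6-phenyl-2H-pyran-4-yl 3-methyl-3-[(triethylsilyl)oxy]butanoate | C=CC(C)(C)c1c(OC(=O)CC(C)(C)O[Si](CC)(CC)CC)cc(-c2ccccc2)oc1=O | intermediate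
19 | 3-(2-methylbut-3-en-2-yl)-2-oxo-6-phenyl-2H-pyran-4-yl 3-hydroxy-3-methylbutanoate | C=CC(C)(C)c1c(OC(=O)CC(C)(C)O)cc(-c2ccccc2)oc1=O | target

Total step count: 9

Longest linear sequence: 7 steps (steps 1, 2, 3, 5, 6, 8, 9, from 1 to 19); steps 4 and 7 are one-step side branches.

Steps most likely to fail

Step 5. The doubly stabilised ylide may persist without rearranging, the sulfide may slow the catalyst by coordination, or the carbenoid may add to the alkene of the sulfide. The fallback brings in the reverse-prenyl group by an oxygen-to-carbon Claisen shift and sets out from 5. Mitsunobu etherification with 3-methylbut-2-en-1-ol (PPh3, DIAD, THF) should give 4-[(3-methylbut-2-en-1-yl)oxy]-6-phenyl-2H-pyran-2-one F1. Heating F1 in N,N-diethylaniline with Ac2O and NaOAc should bring about the aromatic Claisen rearrangement to C3 and trap the rearranged enol at once as 3-(2-methylbut-3-en-2-yl)-2-oxo-6-phenyl-2H-pyran-4-yl acetate F2. The trapping keeps the hydroxyl from cyclising onto the vinyl group. K2CO3 in MeOH at 0 °C should then remove the acetyl group, and the route is rejoined at 13.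

Step 6. The thiolate may add to the C5=C6 enone or open the lactone in competition with attack at sulfur, or the freed 4-hydroxyl may close onto the vinyl group during acidification. The fallback replaces the polar cleavage by single-electron reduction and sets out from 11. SmI2 in THF/MeOH at −78 °C should cleave the C3–S bond of the α-sulfenyl dicarbonyl unit, and quenching with pH 7 buffer should give 13 directly, where the route is rejoined. No new compound is formed (F0).

Step 9. The activated enol ester may be lost during desilylation, by hydrolysis or by the freed tertiary hydroxyl closing onto its own carbonyl with expulsion of the pyranone. The fallback removes the protecting group from the plan and sets out from 13. Steglich esterification of 13 with unprotected 14 (EDC·HCl, DMAP, CH2Cl2, 0 °C) should give 19 directly, since the hindered tertiary hydroxyl is too poor a nucleophile to compete, and the route is rejoined at 19. No new compound is formed (F0).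

Further compounds
F1 | step 5 | 4-[(3-methylbut-2-en-1-yl)oxy]-6-phenyl-2H-pyran-2-one | CC(C)=CCOc1cc(-c2ccccc2)oc(=O)c1
F2 | step 5 | 3-(2-methylbut-3-en-2-yl)-2-oxo-6-phenyl-2H-pyran-4-yl acetate | C=CC(C)(C)c1c(OC(C)=O)cc(-c2ccccc2)oc1=O
F0 | step 6 | none | none
F0 | step 9 | none | none
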